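## The problem

Target 19 is a biflavonoid. C5' of ring B of a (2S)-5,7,3',4'-tetrahydroxyflavanone is bonded to C6'' of apigenin (flavanone atoms unprimed, ring B primed, flavone atoms double-primed). The biaryl bond lies between two oxygenated carbons (C5'', C7'') on the flavone side and next to O4' on the other. It is therefore a hindered axis with three ortho oxygens, and it must be made at C6'' and not at C8''. The only stereocentre is C2; nothing else in the molecule can control it, so it must come from a catalyst and then survive every later step. C2 is benzylic, para to O4' and β to the C4 carbonyl: base opens ring C by retro-oxa-Michael reaction to the 2'-hydroxychalcone and acid ionises C2–O1, and either racemises the flavanone. Seven phenols must be masked and released at the end under neutral conditions that spare the flavone enone, the aryl ketone and the benzylic ether of ring C. The enabling feature is that O1–C8a is an aryl ether bond of ring A. With a bromide on C8a, ring C can be closed by arylating a C2 alcohol through its O–H bond, so the C2–O bond is made earlier by ketone reduction on an open chain and is never touched again. The C4 oxygen could only close a four-membered ring and cannot compete.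

## Retrosynthesis

**End game.** Target 19 is traced to hepta-O-benzyl flavanone 18 by cleaving seven O–benzyl bonds. Benzyl ethers are chosen over methyl or silyl ethers because hydrogenolysis is neutral and the flavanone then never meets base or strong acid. Ketone 18 is traced to flavan-4-ol 17 by a change of oxidation level at C4. Carrying C4 as a carbinol through the ring closure removes the β-aryloxy ketone, and with it retro-aldol and elimination pathways, from the only basic, hot step. The forward oxidation must be neutral.

**Key disconnection.** In 17 the bond O1–C8a is cut, giving the open-chain (1S,3S)-diol 16 with a bromide on ring A ortho to the chain. The neighbouring cut, O1–C2, would make the bond at the ionisable benzylic carbon (inversion, or an equilibrating conjugate addition). The chosen cut leaves all four bonds at C2 untouched. The forward step must arylate one of two secondary benzylic alkoxides; ring size decides which. Copper is preferred to palladium, whose secondary alkoxides undergo β-hydride elimination easily.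

**Carbinols.** Diol 16 is traced to β-hydroxy ketone 15 (C1–H bond) and 15 to the 1,3-diketone 14 (C3–H bond). This removes both stereocentres and leaves an achiral precursor. The forward reactions must reduce only the carbonyl next to ring B, with catalyst control of the face, and then reduce the hindered ring A carbonyl without touching the flavone carbonyl. The ring A carbonyl is flanked by bromine and a benzyloxy group, which differentiates the two ketones. The hydroxyl made first can then direct the second hydride.

**Three-carbon chain.** In 14 the bond between the ring B carbonyl carbon and the central methylene (the future C2–C3 bond) is cut. This gives methyl ester 10 and methyl ketone 13 for a crossed Claisen condensation. Only 13 can enolise and only 10 can acylate; the opposite polarity would need a doubly ortho-substituted benzoate as acyl donor. Ester 10 comes from aldehyde 9 by oxidative esterification.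

**Biaryl bond.** In 9 the C5'–C6'' bond is cut to boronate 4 and iodide 8. Boron is put on ring B, which has only one ortho oxygen, because a 2,6-dialkoxyarylboron reagent would protodeboronate. The forward coupling must tolerate three ortho substituents and an aldehyde.

**Flavone half.** Iodide 8 is traced through 7 and 6 to apigenin 5, which is commercial with all fifteen carbons and the right oxygenation. The order matters: the two unchelated phenols are benzylated first, the free chelated 5''-hydroxyl then directs iodination to C6'', and only then is the last phenol benzylated.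

**Ring B and ring A pieces.** Boronate 4 is traced through iodide 3 and catechol 2 to 5-iodovanillin 1, which already has the iodine where the biaryl bond is needed. Ketone 13 is traced through 12 to 5-bromoresorcinol 11 by C-acetylation next to the bromine and benzylation.

## Roads not taken

**Alternative 1:** Here the flavone ring A is built and not bought: its C4a''–C8a'' bond is cut. In the forward direction the symmetric diketo diester A1 would undergo a Dieckmann condensation. A methylene next to one ester attacks the other ester, and the cyclic trione enolises to the aromatic methyl 3-aryl-2,4,6-trihydroxybenzoate A2.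
- Merits: the hindered biaryl bond is never made by cross-coupling, because the aryl group sits on carbon before the ring exists. The symmetry of A1 allows only one Dieckmann product. In this respect it is more secure than the coupling of step 7.
- Weak points: the pyranone must still be built on A2 from the ester. The two phenols ortho to the ester then have to be told apart: closure through the one next to the aryl group gives the 8''-aryl isomer, so the regiochemical question returns. A1 is itself several C–C bond formations from commercial material. The alternative does nothing for C2.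
- Comparison: the chosen plan sets against it three steps from apigenin 5 to iodide 8, a hydroxyl-directed C6'' iodination, and a ligand made for hindered couplings.

**Alternative 2:** Three bonds of the flavone pyranone are cut (C4a''–C4'', C4''–C3'', O1''–C2''). In the forward direction the ortho-iodophenol A3, the alkyne A4 and carbon monoxide A5 would combine under palladium catalysis with an amine base to give flavone A6.
- Merits: three bonds and a ring in one step, and the aryl position is fixed by the iodide. For the flavone ring it is more convergent than the chosen route.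
- Weak points: A3 is a phloroglucinol biaryl that needs one free phenol, one iodide and two benzyl ethers in defined positions. The selectivity problem that apigenin solves by its chelated hydroxyl is thereby moved to a less helpful substrate. The acylpalladium or alkynone intermediate can close 6-endo to the flavone or 5-exo to an aurone. Oxidative addition at an iodide flanked by two oxygens is slow, so non-carbonylative coupling to a benzofuran competes.
- Comparison: the chosen plan buys the ring that this alternative builds. Like alternative 1, this one does not address C2.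

**Alternative 3:** This cuts O1–C2, the neighbour of the chosen bond. In the forward direction the free phenol of the alkylidene β-keto ester A7 would add to the benzylic alkene carbon under a bifunctional cinchona thiourea. This closes ring C and sets C2 to give the 3-tert-butoxycarbonyl flavanone A8, which would then lose its ester.
- Merits: ring closure and stereocentre come in one catalytic step, C4 stays a ketone, and A7 would arise from aldehyde 9 in one condensation. It is about three steps shorter than steps 8 and 11 to 15, and here it is better.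
- Weak points: the C2–O1 bond is formed in a reversible conjugate addition at the carbon that ionises most easily. The para oxygen of ring B and the 5-benzyloxy group of ring A both favour the open form, so the enantiomeric purity can erode during the reaction and during acidic removal of the ester. The catalyst would also have to discriminate faces on a ring B carrying a bulky flavone.
- Comparison: the chosen plan sets against it an irreversible ketone reduction that fixes C2 and a ring closure that touches no bond at C2. The price is the reduction and re-oxidation at C4.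

Key step: step 14

Remark (assumption): the C5'–C6'' axis has three ortho oxygens; it is assumed to rotate fast enough at room temperature that no separable atropisomers arise, so it is drawn without a descriptor (signal broadening by rotamers in the benzylated intermediates would not be surprising).

Abbreviations used in names: Fl = 5,7-bis(benzyloxy)-2-[4-(benzyloxy)phenyl]-4-oxo-4H-chromen-6-yl; ArB = 3,4-bis(benzyloxy)-5-Fl-phenyl; ArA = 2,4-bis(benzyloxy)-6-bromophenyl.

## Route

Step 1
Reactants: 1 5-iodovanillin (4-hydroxy-3-iodo-5-methoxybenzaldehyde)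
Product: 2 3,4-dihydroxy-5-iodobenzaldehyde
Conditions: AlCl3, pyridine, CH2Cl2, reflux; then 2 M HCl
Reagents that add atoms: none
Why: Lewis-acid demethylation of an aryl methyl ether ortho to a free phenol; the aluminium phenoxide chelates the methoxy oxygen and pyridine takes the methyl group, while aldehyde and iodide are inert.

Step 2
Reactants: 2 3,4-dihydroxy-5-iodobenzaldehyde
Product: 3 3,4-bis(benzyloxy)-5-iodobenzaldehyde
Conditions: BnBr, K2CO3, DMF, 60 °C
Reagents that add atoms: benzyl bromide, BrCc1ccccc1
Why: Williamson ether synthesis on both catechol hydroxyls; benzyl is chosen so that all phenols can be freed together by neutral hydrogenolysis.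

Step 3
Reactants: 3 3,4-bis(benzyloxy)-5-iodobenzaldehyde
Product: 4 3,4-bis(benzyloxy)-5-(4,4,5,5-tetramethyl-1,3,2-dioxaborolan-2-yl)benzaldehyde
Conditions: B2pin2, PdCl2(dppf) (cat.), KOAc, 1,4-dioxane, 85 °C
Reagents that add atoms: bis(pinacolato)diboron, CC1(C)OB(OC1(C)C)B1OC(C)(C)C(C)(C)O1
Why: Miyaura borylation; zerovalent palladium inserts into the C–I bond and acetate-assisted transmetalation delivers boron, and the weak base leaves the aldehyde alone.

Step 4
Reactants: 5 apigenin
Product: 6 7-(benzyloxy)-2-[4-(benzyloxy)phenyl]-5-hydroxy-4H-chromen-4-one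
Conditions: BnBr (2.2 equiv), K2CO3, acetone, reflux
Reagents that add atoms: benzyl bromide, BrCc1ccccc1
Why: Williamson ether synthesis selective for the two unchelated phenols; the 5''-hydroxyl is hydrogen-bonded to the C4'' carbonyl and is not alkylated with a limited amount of halide.

Step 5
Reactants: 6 7-(benzyloxy)-2-[4-(benzyloxy)phenyl]-5-hydroxy-4H-chromen-4-one
Product: 7 7-(benzyloxy)-2-[4-(benzyloxy)phenyl]-5-hydroxy-6-iodo-4H-chromen-4-one
Conditions: BnMe3N·ICl2, CaCO3, CH2Cl2/MeOH, rt
Reagents that add atoms: benzyltrimethylammonium dichloroiodate, C[N+](C)(C)Cc1ccccc1.Cl[I-]Cl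
Why: Electrophilic aromatic iodination; in 5-hydroxy-7-alkoxyflavones the free chelated hydroxyl directs the electrophile to the ortho carbon C6'' (fully alkylated congeners react at C8''), and CaCO3 removes the HCl formed.

Step 6
Reactants: 7 7-(benzyloxy)-2-[4-(benzyloxy)phenyl]-5-hydroxy-6-iodo-4H-chromen-4-one
Product: 8 5,7-bis(benzyloxy)-2-[4-(benzyloxy)phenyl]-6-iodo-4H-chromen-4-one
Conditions: BnBr, K2CO3, DMF, 80 °C
Reagents that add atoms: benzyl bromide, BrCc1ccccc1
Why: Williamson ether synthesis on the chelated phenol under more forcing conditions; it is done only now because the free hydroxyl was needed to steer the iodination.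

Step 7
Reactants: 4 3,4-bis(benzyloxy)-5-(4,4,5,5-tetramethyl-1,3,2-dioxaborolan-2-yl)benzaldehyde; 8 5,7-bis(benzyloxy)-2-[4-(benzyloxy)phenyl]-6-iodo-4H-chromen-4-one
Product: 9 3,4-bis(benzyloxy)-5-Fl-benzaldehyde
Conditions: Pd(OAc)2 (cat.), SPhos, K3PO4, toluene/H2O (10:1), 100 °C
Reagents that add atoms: none
Why: Suzuki–Miyaura coupling forming the C5'–C6'' bond; the electron-rich dialkylbiarylphosphine speeds oxidative addition at the doubly flanked iodide and reductive elimination of the tri-ortho-substituted biaryl, and the boron partner has only one ortho oxygen.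

Step 8
Reactants: 9 3,4-bis(benzyloxy)-5-Fl-benzaldehyde
Product: 10 methyl 3,4-bis(benzyloxy)-5-Fl-benzoate
Conditions: I2, KOH, MeOH/THF, 0 °C
Reagents that add atoms: methanol, CO
Why: Oxidative esterification of an aromatic aldehyde; the hemiacetal formed in alkaline methanol is oxidised by hypoiodite to the methyl ester, giving the acyl donor for the Claisen condensation.

Step 9
Reactants: 11 5-bromoresorcinol
Product: 12 1-(2-bromo-4,6-dihydroxyphenyl)ethanone
Conditions: AcOH, BF3·OEt2, 90 °C; then H2O
Reagents that add atoms: acetic acid, CC(=O)O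
Why: Friedel–Crafts (Nencki-type) C-acylation of a resorcinol; attack should occur para to one hydroxyl and ortho to the other, next to the bromine, as with other 5-substituted resorcinols, and the difluoroboron chelate of the product prevents a second acylation.

Step 10
Reactants: 12 1-(2-bromo-4,6-dihydroxyphenyl)ethanone
Product: 13 1-[2,4-bis(benzyloxy)-6-bromophenyl]ethanone
Conditions: BnBr, K2CO3, DMF, 70 °C
Reagents that add atoms: benzyl bromide, BrCc1ccccc1
Why: Williamson ether synthesis on both phenols, the chelated ortho hydroxyl included under warm carbonate in DMF.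

Step 11
Reactants: 10 methyl 3,4-bis(benzyloxy)-5-Fl-benzoate; 13 1-[2,4-bis(benzyloxy)-6-bromophenyl]ethanone
Product: 14 1-ArA-3-ArB-propane-1,3-dione
Conditions: LiHMDS (3 equiv), THF, 0 °C → rt; then 1 M HCl
Reagents that add atoms: none
Why: Crossed Claisen condensation; only the methyl ketone can enolise and only the ester can acylate, the hindered ketone carbonyl resists self-aldol addition, and deprotonation of the 1,3-diketone drives the reaction.

Step 12
Reactants: 14 1-ArA-3-ArB-propane-1,3-dione
Product: 15 (3S)-1-ArA-3-ArB-3-hydroxypropan-1-one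
Conditions: RuCl[(S,S)-TsDPEN](p-cymene) (cat.), HCO2H/Et3N (5:2), CH2Cl2, 30 °C
Reagents that add atoms: none
Why: Noyori–Ikariya asymmetric transfer hydrogenation of a 1,3-diketone stopped at the β-hydroxy ketone; the ring A carbonyl is flanked by bromine and a benzyloxy group and is shielded, so the divalent ruthenium hydride should reduce only the ring B carbonyl. The (S,S)-ligand should deliver hydride to its Re face as with simple aryl ketones, giving the (S)-carbinol (the future C2), and loss of CO2 makes the reduction irreversible.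

Step 13
Reactants: 15 (3S)-1-ArA-3-ArB-3-hydroxypropan-1-one
Product: 16 (1S,3S)-1-ArA-3-ArB-propane-1,3-diol
Conditions: Me4NBH(OAc)3, MeCN/AcOH/CH2Cl2, −30 °C
Reagents that add atoms: none
Why: Evans–Saksena hydroxyl-directed reduction; the C3 hydroxyl binds boron and delivers hydride intramolecularly through a chair, which should give the 1,3-anti diol and so the (1S) centre. The reagent does not reduce carbonyls without a neighbouring hydroxyl, so the flavone carbonyl is safe, and the C1 configuration is immaterial because it is removed in step 15.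

Step 14
Reactants: 16 (1S,3S)-1-ArA-3-ArB-propane-1,3-diol
Product: 17 (2S,4S)-5,7-bis(benzyloxy)-2-ArB-chroman-4-ol (2,4-cis)
Conditions: CuI (20 mol %), 1,10-phenanthroline (40 mol %), Cs2CO3, toluene (0.01 M), 110 °C, Ar
Reagents that add atoms: none
Why: Cs2CO3 deprotonates the C3 hydroxyl (the future O1) and the alkoxide binds (phen)CuI to give a monovalent copper alkoxide; oxidative addition into the neighbouring C–Br bond gives a trivalent copper aryl alkoxide, and C–O reductive elimination forms O1–C8a and returns monovalent copper. The closest known reaction type is the Ullmann-type copper-catalysed intramolecular O-arylation of secondary alcohols with aryl bromides, which gives chromans and 2-arylchromans. Ring C closes in a six-membered exo mode (the bromide leaves outside the new ring) by reductive elimination from a seven-membered oxa-cupracycle. No stereocentre is formed: C2 keeps its (S) configuration because only its O–H bond reacts, and C4 is untouched. The step needs site selectivity between the two hydroxyls, and ring size secures it, since the C4 oxygen could only close a four-membered ring; the anti diol also places the aryl group and the C4 hydroxyl both equatorial in the closing ring. Copper is preferred to palladium because a palladium alkoxide of a secondary benzylic alcohol would readily undergo β-hydride elimination, and C4 is carried as the alcohol so that carbonate at 110 °C cannot cause retro-aldol cleavage or dehydration. High dilution and exclusion of air should suppress intermolecular etherification and oxidation of the carbinols.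

Step 15
Reactants: 17 (2S,4S)-5,7-bis(benzyloxy)-2-ArB-chroman-4-ol
Product: 18 (2S)-5,7-bis(benzyloxy)-2-ArB-chroman-4-one
Conditions: DMP, CH2Cl2, 0 °C → rt
Reagents that add atoms: none
Why: Dess–Martin oxidation of the secondary benzylic alcohol to the aryl ketone under neutral conditions; no base is present, so ring C cannot open by retro-oxa-Michael reaction and C2 stays (S).

Step 16
Reactants: 18 (2S)-5,7-bis(benzyloxy)-2-ArB-chroman-4-one
Product: 19 (2S)-2-{3,4-dihydroxy-5-[5,7-dihydroxy-2-(4-hydroxyphenyl)-4-oxo-4H-chromen-6-yl]phenyl}-5,7-dihydroxychroman-4-one (the target)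
Conditions: H2 (1 atm), 10% Pd/C, EtOAc/MeOH, rt
Reagents that add atoms: none
Why: Hydrogenolysis of the seven aryl benzyl ethers; the conditions are neutral, and at one atmosphere and room temperature aryl benzyl ethers should cleave well before the cyclic benzylic ether, the aryl ketone or the flavone C2''–C3'' bond react.

## Compound list

1 | 5-iodovanillin | COc1cc(C=O)cc(I)c1O | starting material
2 | 3,4-dihydroxy-5-iodobenzaldehyde | O=Cc1cc(O)c(O)c(I)c1 | intermediate
3 | 3,4-bis(benzyloxy)-5-iodobenzaldehyde | O=Cc1cc(OCc2ccccc2)c(OCc2ccccc2)c(I)c1 | intermediate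
4 | 3,4-bis(benzyloxy)-5-(4,4,5,5-tetramethyl-1,3,2-dioxaborolan-2-yl)benzaldehyde | O=Cc1cc(OCc2ccccc2)c(OCc2ccccc2)c(B2OC(C)(C)C(C)(C)O2)c1 | intermediate
5 | apigenin | O=c1cc(-c2ccc(O)cc2)oc2cc(O)cc(O)c12 | starting material
6 | 7-(benzyloxy)-2-[4-(benzyloxy)phenyl]-5-hydroxy-4H-chromen-4-one | O=c1cc(-c2ccc(OCc3ccccc3)cc2)oc2cc(OCc3ccccc3)cc(O)c12 | intermediate
7 | 7-(benzyloxy)-2-[4-(benzyloxy)phenyl]-5-hydroxy-6-iodo-4H-chromen-4-one | O=c1cc(-c2ccc(OCc3ccccc3)cc2)oc2cc(OCc3ccccc3)c(I)c(O)c12 | intermediate
8 | 5,7-bis(benzyloxy)-2-[4-(benzyloxy)phenyl]-6-iodo-4H-chromen-4-one | O=c1cc(-c2ccc(OCc3ccccc3)cc2)oc2cc(OCc3ccccc3)c(I)c(OCc3ccccc3)c12 | intermediate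
9 | 3,4-bis(benzyloxy)-5-{5,7-bis(benzyloxy)-2-[4-(benzyloxy)phenyl]-4-oxo-4H-chromen-6-yl}benzaldehyde | O=Cc1cc(OCc2ccccc2)c(OCc2ccccc2)c(-c2c(OCc3ccccc3)cc3oc(-c4ccc(OCc5ccccc5)cc4)cc(=O)c3c2OCc2ccccc2)c1 | intermediate
10 | methyl 3,4-bis(benzyloxy)-5-{5,7-bis(benzyloxy)-2-[4-(benzyloxy)phenyl]-4-oxo-4H-chromen-6-yl}benzoate | COC(=O)c1cc(OCc2ccccc2)c(OCc2ccccc2)c(-c2c(OCc3ccccc3)cc3oc(-c4ccc(OCc5ccccc5)cc4)cc(=O)c3c2OCc2ccccc2)c1 | intermediate
11 | 5-bromoresorcinol | Oc1cc(O)cc(Br)c1 | starting material
12 | 1-(2-bromo-4,6-dihydroxyphenyl)ethanone | CC(=O)c1c(O)cc(O)cc1Br | intermediate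
13 | 1-[2,4-bis(benzyloxy)-6-bromophenyl]ethanone | CC(=O)c1c(OCc2ccccc2)cc(OCc2ccccc2)cc1Br | intermediate
14 | 1-[2,4-bis(benzyloxy)-6-bromophenyl]-3-ArB-propane-1,3-dione | O=C(CC(=O)c1cc(OCc2ccccc2)c(OCc2ccccc2)c(-c2c(OCc3ccccc3)cc3oc(-c4ccc(OCc5ccccc5)cc4)cc(=O)c3c2OCc2ccccc2)c1)c1c(OCc2ccccc2)cc(OCc2ccccc2)cc1Br | intermediate
15 | (3S)-1-[2,4-bis(benzyloxy)-6-bromophenyl]-3-ArB-3-hydroxypropan-1-one | O=C(C[C@@H](c1cc(OCc2ccccc2)c(OCc2ccccc2)c(-c2c(OCc3ccccc3)cc3oc(-c4ccc(OCc5ccccc5)cc4)cc(=O)c3c2OCc2ccccc2)c1)O)c1c(OCc2ccccc2)cc(OCc2ccccc2)cc1Br | intermediate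
16 | (1S,3S)-1-[2,4-bis(benzyloxy)-6-bromophenyl]-3-ArB-propane-1,3-diol (anti) | O[C@@H](C[C@@H](c1cc(OCc2ccccc2)c(OCc2ccccc2)c(-c2c(OCc3ccccc3)cc3oc(-c4ccc(OCc5ccccc5)cc4)cc(=O)c3c2OCc2ccccc2)c1)O)c1c(OCc2ccccc2)cc(OCc2ccccc2)cc1Br | intermediate
17 | (2S,4S)-5,7-bis(benzyloxy)-2-ArB-chroman-4-ol (2,4-cis) | O[C@H]1C[C@@H](c2cc(OCc3ccccc3)c(OCc3ccccc3)c(-c3c(OCc4ccccc4)cc4oc(-c5ccc(OCc6ccccc6)cc5)cc(=O)c4c3OCc3ccccc3)c2)Oc2cc(OCc3ccccc3)cc(OCc3ccccc3)c21 | intermediate
18 | (2S)-5,7-bis(benzyloxy)-2-ArB-chroman-4-one (hepta-O-benzyl flavanone) | O=C1C[C@@H](c2cc(OCc3ccccc3)c(OCc3ccccc3)c(-c3c(OCc4ccccc4)cc4oc(-c5ccc(OCc6ccccc6)cc5)cc(=O)c4c3OCc3ccccc3)c2)Oc2cc(OCc3ccccc3)cc(OCc3ccccc3)c21 | intermediate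
19 | (2S)-2-{3,4-dihydroxy-5-[5,7-dihydroxy-2-(4-hydroxyphenyl)-4-oxo-4H-chromen-6-yl]phenyl}-5,7-dihydroxychroman-4-one | O=C1C[C@@H](c2cc(O)c(O)c(-c3c(O)cc4oc(-c5ccc(O)cc5)cc(=O)c4c3O)c2)Oc2cc(O)cc(O)c21 | target

## Step count and risks

Total: 16 steps. Longest linear sequence: 11 steps (steps 1, 2, 3, 7, 8, 11, 12, 13, 14, 15, 16).

**Step 14 (key step).**
- What may go wrong: the copper alkoxide of the wrong (C1) hydroxyl may undergo β-hydride elimination, which would oxidise that carbinol and reduce off the bromide; intermolecular etherification may also compete if the closure is slow.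
- Fallback: the C1 hydroxyl is masked before the closure. Diol 16 is silylated at the unhindered C3 hydroxyl (TESCl, imidazole, DMF, −20 °C) to give (1S,3S)-1-ArA-3-ArB-3-(triethylsilyloxy)propan-1-ol F1. The hindered C1 hydroxyl is then silylated (TBSOTf, 2,6-lutidine) to give (1S,3S)-1-ArA-3-ArB-1-(tert-butyldimethylsilyloxy)-3-(triethylsilyloxy)propane F2. The triethylsilyl group alone is removed (HF·pyridine, pyridine, THF, 0 °C) to give (1S,3S)-3-ArB-3-(tert-butyldimethylsilyloxy)-3-ArA-propan-1-ol, that is (1S,3S)-1-ArB-3-ArA-3-(tert-butyldimethylsilyloxy)propan-1-ol F3. The same copper closure on this single free alcohol gives (2S,4S)-5,7-bis(benzyloxy)-2-ArB-4-(tert-butyldimethylsilyloxy)chroman F4, and TBAF returns the route to 17.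

**Step 12.**
- What may go wrong: hydride transfer may stall because the diketone rests as its chelated enol, may occur at the wrong carbonyl, or may give low facial selectivity on this hindered substrate.
- Fallback: the stereocentre is set by epoxidation instead. Aldehyde 9 and ketone 13 are condensed (KOH, EtOH/THF, Claisen–Schmidt) to (E)-1-ArA-3-ArB-prop-2-en-1-one F5. Juliá–Colonna epoxidation (poly-D-leucine, urea–H2O2, DBU, THF) gives (2S,3R)-2,3-epoxy-1-ArA-3-ArB-propan-1-one F6. Reductive cleavage of the Cα–O bond (PhSeSePh, NaBH4, AcOH, EtOH) keeps the Cβ–O bond and returns the route to 15.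

**Step 7.**
- What may go wrong: transmetalation at the doubly flanked arylpalladium may be slow, so that protodeboronation of 4 and reduction of the iodide take over.
- Fallback: the coupling is run before the third benzyl group is installed. Iodide 7, whose free hydroxyl is a smaller flank, is coupled with 4 under the same catalyst type to give 3,4-bis(benzyloxy)-5-{7-(benzyloxy)-2-[4-(benzyloxy)phenyl]-5-hydroxy-4-oxo-4H-chromen-6-yl}benzaldehyde F7. Benzylation (BnBr, Cs2CO3, DMF, 80 °C) then returns the route to 9.

**Step 9.**
- What may go wrong: the bromine deactivates the ring, so acylation may stop at the O-acetate or occur between the two hydroxyls.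
- Fallback: the carbon is introduced as a formyl group on the ether. Compound 11 is benzylated to 1,3-bis(benzyloxy)-5-bromobenzene F8. Vilsmeier–Haack formylation (POCl3, DMF) gives 2,4-bis(benzyloxy)-6-bromobenzaldehyde F9. MeMgBr addition gives racemic 1-[2,4-bis(benzyloxy)-6-bromophenyl]ethanol F10, and Dess–Martin oxidation returns the route to 13.

**Step 16.**
- What may go wrong: over-reduction, namely hydrogenolysis of the benzylic C2–O1 bond to a dihydrochalcone or saturation of the flavone C2''–C3'' bond, before the hindered benzyl ethers are gone.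
- Fallback: the ethers are cleaved without hydrogen, by BCl3 with pentamethylbenzene as cation scavenger in CH2Cl2 at −78 °C. This leads from 18 directly to 19 and makes no new compound (entry F0).

## Further compounds

F1 | step 14 | (1S,3S)-1-ArA-3-ArB-3-(triethylsilyloxy)propan-1-ol | O[C@@H](C[C@@H](c1cc(OCc2ccccc2)c(OCc2ccccc2)c(-c2c(OCc3ccccc3)cc3oc(-c4ccc(OCc5ccccc5)cc4)cc(=O)c3c2OCc2ccccc2)c1)O[Si](CC)(CC)CC)c1c(OCc2ccccc2)cc(OCc2ccccc2)cc1Br
F2 | step 14 | (1S,3S)-1-ArA-3-ArB-1-(tert-butyldimethylsilyloxy)-3-(triethylsilyloxy)propane | CC(C)(C)[Si](C)(C)O[C@@H](C[C@@H](c1cc(OCc2ccccc2)c(OCc2ccccc2)c(-c2c(OCc3ccccc3)cc3oc(-c4ccc(OCc5ccccc5)cc4)cc(=O)c3c2OCc2ccccc2)c1)O[Si](CC)(CC)CC)c1c(OCc2ccccc2)cc(OCc2ccccc2)cc1Br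
F3 | step 14 | (1S,3S)-1-ArB-3-ArA-3-(tert-butyldimethylsilyloxy)propan-1-ol | CC(C)(C)[Si](C)(C)O[C@@H](C[C@@H](c1cc(OCc2ccccc2)c(OCc2ccccc2)c(-c2c(OCc3ccccc3)cc3oc(-c4ccc(OCc5ccccc5)cc4)cc(=O)c3c2OCc2ccccc2)c1)O)c1c(OCc2ccccc2)cc(OCc2ccccc2)cc1Br
F4 | step 14 | (2S,4S)-5,7-bis(benzyloxy)-2-ArB-4-(tert-butyldimethylsilyloxy)chroman | CC(C)(C)[Si](C)(C)O[C@H]1C[C@@H](c2cc(OCc3ccccc3)c(OCc3ccccc3)c(-c3c(OCc4ccccc4)cc4oc(-c5ccc(OCc6ccccc6)cc5)cc(=O)c4c3OCc3ccccc3)c2)Oc2cc(OCc3ccccc3)cc(OCc3ccccc3)c21
F5 | step 12 | (E)-1-ArA-3-ArB-prop-2-en-1-one | O=C(/C=C/c1cc(OCc2ccccc2)c(OCc2ccccc2)c(-c2c(OCc3ccccc3)cc3oc(-c4ccc(OCc5ccccc5)cc4)cc(=O)c3c2OCc2ccccc2)c1)c1c(OCc2ccccc2)cc(OCc2ccccc2)cc1Br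
F6 | step 12 | (2S,3R)-2,3-epoxy-1-ArA-3-ArB-propan-1-one | O=C([C@H]6O[C@@H]6c1cc(OCc2ccccc2)c(OCc2ccccc2)c(-c2c(OCc3ccccc3)cc3oc(-c4ccc(OCc5ccccc5)cc4)cc(=O)c3c2OCc2ccccc2)c1)c1c(OCc2ccccc2)cc(OCc2ccccc2)cc1Br
F7 | step 7 | 3,4-bis(benzyloxy)-5-{7-(benzyloxy)-2-[4-(benzyloxy)phenyl]-5-hydroxy-4-oxo-4H-chromen-6-yl}benzaldehyde | O=Cc1cc(OCc2ccccc2)c(OCc2ccccc2)c(-c2c(OCc3ccccc3)cc3oc(-c4ccc(OCc5ccccc5)cc4)cc(=O)c3c2O)c1
F8 | step 9 | 1,3-bis(benzyloxy)-5-bromobenzene | Brc1cc(OCc2ccccc2)cc(OCc2ccccc2)c1
F9 | step 9 | 2,4-bis(benzyloxy)-6-bromobenzaldehyde | O=Cc1c(OCc2ccccc2)cc(OCc2ccccc2)cc1Br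
F10 | step 9 | 1-[2,4-bis(benzyloxy)-6-bromophenyl]ethanol (racemic) | CC(O)c1c(OCc2ccccc2)cc(OCc2ccccc2)cc1Br
F0 | step 16 | none | none
A1 | alternative 1 | dimethyl 4-[2,3-bis(benzyloxy)-5-(1,3-dioxolan-2-yl)phenyl]-3,5-dioxoheptanedioate | COC(=O)CC(=O)C(C(=O)CC(=O)OC)c1cc(C2OCCO2)cc(OCc2ccccc2)c1OCc1ccccc1
A2 | alternative 1 | methyl 3-[2,3-bis(benzyloxy)-5-(1,3-dioxolan-2-yl)phenyl]-2,4,6-trihydroxybenzoate | COC(=O)c1c(O)cc(O)c(-c2cc(C3OCCO3)cc(OCc3ccccc3)c2OCc2ccccc2)c1O
A3 | alternative 2 | 3,5-bis(benzyloxy)-4-[2,3-bis(benzyloxy)-5-(1,3-dioxolan-2-yl)phenyl]-2-iodophenol | Oc1cc(OCc2ccccc2)c(-c2cc(C3OCCO3)cc(OCc3ccccc3)c2OCc2ccccc2)c(OCc2ccccc2)c1I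
A4 | alternative 2 | 1-(benzyloxy)-4-ethynylbenzene | C#Cc1ccc(OCc2ccccc2)cc1
A5 | alternative 2 | carbon monoxide | [C-]#[O+]
A6 | alternative 2 | 5,7-bis(benzyloxy)-2-[4-(benzyloxy)phenyl]-6-[2,3-bis(benzyloxy)-5-(1,3-dioxolan-2-yl)phenyl]-4H-chromen-4-one | O=c1cc(-c2ccc(OCc3ccccc3)cc2)oc2cc(OCc3ccccc3)c(-c3cc(C4OCCO4)cc(OCc4ccccc4)c3OCc3ccccc3)c(OCc3ccccc3)c12
A7 | alternative 3 | tert-butyl 2-[2,4-bis(benzyloxy)-6-hydroxybenzoyl]-3-ArB-prop-2-enoate (alkene geometry not defined) | CC(C)(C)OC(=O)C(=Cc1cc(OCc2ccccc2)c(OCc2ccccc2)c(-c2c(OCc3ccccc3)cc3oc(-c4ccc(OCc5ccccc5)cc4)cc(=O)c3c2OCc2ccccc2)c1)C(=O)c1c(O)cc(OCc2ccccc2)cc1OCc1ccccc1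
A8 | alternative 3 | tert-butyl (2S)-5,7-bis(benzyloxy)-2-ArB-4-oxochroman-3-carboxylate (C3 labile) | O=C1C(C(=O)OC(C)(C)C)[C@@H](c2cc(OCc3ccccc3)c(OCc3ccccc3)c(-c3c(OCc4ccccc4)cc4oc(-c5ccc(OCc6ccccc6)cc5)cc(=O)c4c3OCc3ccccc3)c2)Oc2cc(OCc3ccccc3)cc(OCc3ccccc3)c21
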